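**Retrosynthetic overview**

1. Target 18 comes from the cis-fused keto diol 16 by acetylation at O8 and then senecioylation at O9. Diol 16 comes from the 11-chloro enone 10 by introduction of C8=C9, OsO4 on C8=C9, hydrogenation of C1=C10 and loss of HCl; the C11 chloride masks the isopropenyl group.
2. Enone 10 comes from diketone 8 with HCl, which cleaves the C9–C11 cyclobutane bond and closes ring A by aldol condensation (C1–C10). Ring B is the six-membered ring of the pinane, ring A is formed second, and the cyclobutane is a temporary third ring.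
3. Diketone 8 comes from forming the C4–C5 bond by Michael addition of enol silane 5 of 3-methylnopinone to (E)-pent-3-en-2-one 6; 5 is made in two steps from (+)-nopinone 1.
4. The feature used: on ring B the C5 methyl and C11 (on C7) are 1,3-cis, which is the relation between C3 and the bridge carbon on C5 of nopinone. The C9–C11 bond therefore holds C11 on one face while the side chain is attached to C5 on the other.

Key step: step 3

Remark on numbering: from compound 10 on, eremophilane numbering is used (C2 ketone, C4 and C5 methyls, C7 side chain, C8 and C9 oxygens, C10 ring-fusion CH, C11 side-chain carbon); β is the face of the C5 methyl. In the pinane compounds, nopinone C3 = C5, C5 = C7, C6 = C11, C1 = C9, C2 = C10.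

Assumption: (1R,5S)-(+)-nopinone 1 is bought; it is the ozonolysis product of (−)-β-pinene and its bridgeheads fix C7.

**Route**

Step 1
Reactants: 1 (+)-nopinone
Product: 3 (1R,3S,5S)-3,6,6-trimethylbicyclo[3.1.1]heptan-2-one (3-methylnopinone, methyl anti to the gem-dimethyl bridge), via lithium enolate of nopinone 2 (not isolated)
Conditions: LiN(iPr)2 (LDA), THF, −78 °C; MeI, −78 → −20 °C
Reagents that add atoms: iodomethane, CI
Why: Kinetic enolate alkylation: only C3 can be deprotonated (C1 is a bridgehead) and MeI attacks the enolate face away from the gem-dimethyl bridge, giving the 3S ketone, whose C3 configuration is in any case erased in step 2.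

Step 2
Reactants: 3 3-methylnopinone
Product: 5 (1R,5R)-trimethyl[(3,6,6-trimethylbicyclo[3.1.1]hept-2-en-2-yl)oxy]silane, via lithium enolate of 3-methylnopinone 4 (not isolated)
Conditions: LiN(iPr)2 (LDA), THF, −78 → 0 °C; Me3SiCl, −78 °C → rt
Reagents that add atoms: chlorotrimethylsilane, C[Si](C)(C)Cl
Why: Enolate O-silylation: deprotonation is again possible only at C3, so a single tetrasubstituted enol silane should form and no new stereocentre arises.

Step 3
Reactants: 5 enol silane of 3-methylnopinone; 6 (E)-pent-3-en-2-one
Product: 8 (1R,3R,5R)-3,6,6-trimethyl-3-[(2S)-4-oxopentan-2-yl]bicyclo[3.1.1]heptan-2-one (side chain anti, C3 methyl syn to the gem-dimethyl bridge), via titanium enolate 7 (not isolated)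
Conditions: 6, TiCl4 (1.1 equiv), CH2Cl2, −78 °C; then 5, −78 °C; aq. K2CO3 work-up
Reagents that add atoms: none
Why: Mukaiyama–Michael addition: TiCl4 binds the carbonyl oxygen of 6 and the enol silane 5 attacks C4 of the enone through its C3 (the future C5) in an open transition state, giving titanium enolate 7 and Me3SiCl, and 7 is hydrolysed on work-up. The closest known reaction type is the TiCl4-mediated silyl enol ether version of the Michael step of the Robinson annulation, as run with 2-methylcycloalkanone enol silanes and (E)-pent-3-en-2-one. No ring is closed; only the C4–C5 bond is made. The quaternary centre C5 is controlled by the gem-dimethyl bridge, whose inward methyl covers one face of the enol double bond, so the enone is attached anti to the bridge and the C5 methyl ends syn to it, that is cis to C11. The C4 centre follows from the relative topicity of the open transition state (Si face of the E enone), which in this reaction class places the C4 methyl cis to the C5 methyl after ring closure; this is the less secure element. The step needs site selectivity, which is fixed because the bridgehead C1 cannot enolise, and it needs 1,4-addition without acid cleavage of the cyclobutane, which TiCl4 at −78 °C with basic work-up should secure.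

Step 4
Reactants: 8 diketone
Product: 10 11-chloroeremophil-1(10)-en-2-one, (4S,4aR,6R)-6-(2-chloropropan-2-yl)-4,4a-dimethyl-4,4a,5,6,7,8-hexahydronaphthalen-2(3H)-one, via ring-opened chloro diketone 9 (not isolated)
Conditions: HCl (gas), AcOH, 0 °C → rt
Reagents that add atoms: hydrogen chloride, Cl
Why: Acid-induced fragmentation followed by aldol condensation (Robinson-type ring closure): the protonated strained ketone breaks the C9–C11 cyclobutane bond to a tertiary cation that chloride traps (9), and the methyl ketone then condenses with the ring carbonyl to close ring A as the conjugated enone, with C4, C5 and C7 untouched.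

Step 5
Reactants: 10 chloro enone
Product: 11 11-chloroeremophila-1(10),8-dien-2-one, (4S,4aR,6S)-6-(2-chloropropan-2-yl)-4,4a-dimethyl-4,4a,5,6-tetrahydronaphthalen-2(3H)-one
Conditions: chloranil (1.2 equiv), t-BuOH, reflux
Reagents that add atoms: none
Why: Quinone dehydrogenation of an enone through its heteroannular dienol: hydride abstraction from C8 should give the linear 1(10),8-dienone, as 4-en-3-ones give 4,6-dien-3-ones, and no stereocentre is formed.

Step 6
Reactants: 11 chloro dienone
Product: 12 11-chloro-8α,9α-dihydroxyeremophil-1(10)-en-2-one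
Conditions: OsO4 (5 mol %), NMO, acetone/H2O (10:1), 0 °C → rt
Reagents that add atoms: osmium tetroxide, O=[Os](=O)(=O)=O; N-methylmorpholine N-oxide, C[N+]1([O-])CCOCC1; water, O
Why: Catalytic OsO4/NMO syn-dihydroxylation: OsO4 takes the more electron-rich γ,δ-bond C8=C9 of the dienone from the α face, anti to the allylic C7 CMe2Cl group and the C5 methyl, which sets C8 and C9 with both oxygens α.

Step 7
Reactants: 12 chloro enone diol
Product: 13 11-chloro-8α,9α-(isopropylidenedioxy)eremophil-1(10)-en-2-one
Conditions: Me2C(OMe)2, PPTS (cat.), CH2Cl2, rt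
Reagents that add atoms: 2,2-dimethoxypropane, COC(C)(C)OC
Why: Acetal exchange: the cis-8,9-diol closes a five-membered isopropylidene acetal, which removes the hydroxyls as directing groups and covers the α face of ring B for step 8.

Step 8
Reactants: 13 enone acetonide
Product: 14 11-chloro-8α,9α-(isopropylidenedioxy)-10βH-eremophilan-2-one (cis-fused)
Conditions: H2 (1 atm), palladium on carbon (10% Pd/C), EtOAc, rt
Reagents that add atoms: none
Why: Heterogeneous hydrogenation of the C1=C10 enone bond: hydrogen should reach C10 from the β face because the acetonide blocks the α face next to C10 and 4,5-dimethyl octalones of this kind give cis-fused decalones, so H10 ends cis to the C5 methyl, while the tertiary chloride and the ketone are not reduced under neutral conditions.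

Step 9
Reactants: 14 chloro decalone acetonide
Product: 15 8α,9α-(isopropylidenedioxy)-10βH-eremophil-11-en-2-one
Conditions: activated neutral Al2O3, hexane, rt → 60 °C
Reagents that add atoms: none
Why: Dehydrochlorination of a tertiary chloride on alumina: a methyl proton should be lost in preference to the hindered H7, since the 7(11)-alkene would suffer allylic strain with the C8 oxygen, and this releases the isopropenyl group without touching acetal or ketone.

Step 10
Reactants: 15 isopropenyl acetonide
Product: 16 8α,9α-dihydroxy-10βH-eremophil-11-en-2-one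
Conditions: AcOH/H2O (4:1), 40 °C
Reagents that add atoms: none
Why: Mild acid hydrolysis of the isopropylidene acetal, under which the isopropenyl group and the ketone should survive.

Step 11
Reactants: 16 keto diol
Product: 17 8α-acetoxy-9α-hydroxy-10βH-eremophil-11-en-2-one
Conditions: Ac2O (1.1 equiv), pyridine, CH2Cl2, 0 °C
Reagents that add atoms: acetic anhydride, CC(=O)OC(C)=O
Why: Selective esterification: in the preferred chair of ring B (C7 isopropenyl and C5 methyl equatorial) the 8α-hydroxyl is equatorial while the 9α-hydroxyl is axial and syn-axial to C4, so one equivalent of Ac2O should acylate O8.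

Step 12
Reactants: 17 monoacetate
Product: 18 8α-acetoxy-9α-(3-methylbut-2-enoyloxy)-10βH-eremophil-11-en-2-one (CNP0150397.1)
Conditions: 3-methylbut-2-enoyl chloride, pyridine, DMAP (cat.), CH2Cl2, 0 → 40 °C
Reagents that add atoms: 3-methylbut-2-enoyl chloride, CC(C)=CC(=O)Cl
Why: DMAP-catalysed acylation of the remaining hindered axial 9α-hydroxyl, with pyridine instead of a trialkylamine to avoid deconjugation of the senecioyl group through its vinylketene, while the equatorial C8 acetate has no driving force to migrate.

**Compound list**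

1 | (+)-nopinone, (1R,5S)-6,6-dimethylbicyclo[3.1.1]heptan-2-one | CC1(C)[C@H]2CCC(=O)[C@@H]1C2 | starting material
2 | lithium enolate of nopinone | CC1(C)[C@H]2CC=C(O[Li])[C@@H]1C2 | intermediate
3 | (1R,3S,5S)-3,6,6-trimethylbicyclo[3.1.1]heptan-2-one (3-methylnopinone) | CC1(C)[C@H]2C[C@H](C)C(=O)[C@@H]1C2 | intermediate
4 | lithium enolate of 3-methylnopinone | CC1(C)[C@H]2CC(C)=C(O[Li])[C@@H]1C2 | intermediate
5 | (1R,5R)-trimethyl[(3,6,6-trimethylbicyclo[3.1.1]hept-2-en-2-yl)oxy]silane | CC1(C)[C@H]2CC(C)=C(O[Si](C)(C)C)[C@@H]1C2 | intermediate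
6 | (E)-pent-3-en-2-one | C/C=C/C(C)=O | starting material
7 | trichlorotitanium enolate of 8 (side-chain enolate, double-bond geometry not defined) | CC1(C)[C@H]2C[C@](C)([C@@H](C)C=C(C)O[Ti](Cl)(Cl)Cl)C(=O)[C@@H]1C2 | intermediate
8 | (1R,3R,5R)-3,6,6-trimethyl-3-[(2S)-4-oxopentan-2-yl]bicyclo[3.1.1]heptan-2-one | CC1(C)[C@H]2C[C@](C)([C@@H](C)CC(C)=O)C(=O)[C@@H]1C2 | intermediate
9 | (2R,4R)-4-(2-chloropropan-2-yl)-2-methyl-2-[(2S)-4-oxopentan-2-yl]cyclohexan-1-one | CC(C)(Cl)[C@H]1C[C@](C)([C@@H](C)CC(C)=O)C(=O)CC1 | intermediate
10 | 11-chloroeremophil-1(10)-en-2-one | CC(C)(Cl)[C@H]1C[C@@]2(C)C(=CC(=O)C[C@@H]2C)CC1 | intermediate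
11 | 11-chloroeremophila-1(10),8-dien-2-one | CC(C)(Cl)[C@H]1C[C@@]2(C)C(=CC(=O)C[C@@H]2C)C=C1 | intermediate
12 | 11-chloro-8α,9α-dihydroxyeremophil-1(10)-en-2-one | CC(C)(Cl)[C@H]1C[C@@]2(C)C(=CC(=O)C[C@@H]2C)[C@H](O)[C@@H]1O | intermediate
13 | 11-chloro-8α,9α-(isopropylidenedioxy)eremophil-1(10)-en-2-one | CC(C)(Cl)[C@H]1C[C@@]2(C)C(=CC(=O)C[C@@H]2C)[C@@H]3OC(C)(C)O[C@@H]31 | intermediate
14 | 11-chloro-8α,9α-(isopropylidenedioxy)-10βH-eremophilan-2-one | CC(C)(Cl)[C@H]1C[C@@]2(C)[C@H](CC(=O)C[C@@H]2C)[C@@H]3OC(C)(C)O[C@@H]31 | intermediate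
15 | 8α,9α-(isopropylidenedioxy)-10βH-eremophil-11-en-2-one | C=C(C)[C@H]1C[C@@]2(C)[C@H](CC(=O)C[C@@H]2C)[C@@H]3OC(C)(C)O[C@@H]31 | intermediate
16 | 8α,9α-dihydroxy-10βH-eremophil-11-en-2-one | C=C(C)[C@H]1C[C@@]2(C)[C@H](CC(=O)C[C@@H]2C)[C@H](O)[C@@H]1O | intermediate
17 | 8α-acetoxy-9α-hydroxy-10βH-eremophil-11-en-2-one | C=C(C)[C@H]1C[C@@]2(C)[C@H](CC(=O)C[C@@H]2C)[C@H](O)[C@@H]1OC(C)=O | intermediate
18 | 8α-acetoxy-9α-(3-methylbut-2-enoyloxy)-10βH-eremophil-11-en-2-one (CNP0150397.1) | C=C(C)[C@H]1C[C@@]2(C)[C@H](CC(=O)C[C@@H]2C)[C@H](OC(=O)C=C(C)C)[C@@H]1OC(C)=O | target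

**Step count and risks**

Total step count: 12. Longest linear sequence: 12 steps (1 → 18).

Steps most likely to fail:

1. Step 3 (key step). What may go wrong: weak discrimination between the two faces of the enone, so that the C4 epimer forms alongside, or slow addition of the congested tetrasubstituted enol silane with hydrolysis back to 3. Fallback, setting out from 5 and returning at 8: the enone is replaced by an acceptor whose face is fixed by an auxiliary. (R)-4-Benzyloxazolidin-2-one is N-acylated (n-BuLi, (E)-but-2-enoyl chloride, THF, −78 °C) to (R)-4-benzyl-3-[(E)-but-2-enoyl]oxazolidin-2-one F1. In its TiCl4 chelate (carbonyls syn, enoyl s-cis) the benzyl group should cover the Re face of the β-carbon, so 5 should add anti to its bridge to the Si face (TiCl4, CH2Cl2, −78 °C) and give the imide adduct F2 with the 2S side-chain centre. Transamidation with MeNH(OMe)·HCl/AlMe3 (CH2Cl2, 0 °C) would give the N-methoxy-N-methylamide F3. MeMgBr (THF, −20 °C) would then convert the amide, but not the hindered ring ketone, into the methyl ketone 8.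

2. Step 5. What may go wrong: loss of HCl from C11 through the extended enol of the dienone at reflux, or dehydrogenation at the wrong site and over-oxidation. Fallback, setting out from 10 and returning at 11: the enone is converted under thermodynamic conditions (t-BuMe2SiOTf, Et3N, CH2Cl2, 0 °C) into the heteroannular silyl dienol ether, 2-(tert-butyldimethylsilyloxy)-11-chloroeremophila-1,9-diene F4. This is oxidised at room temperature with Pd(OAc)2 in MeCN (Saegusa–Ito oxidation) to the linear dienone 11, without heating and without a quinone.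

3. Step 8. What may go wrong: delivery of hydrogen to the α face of C10, giving the trans-fused decalone, or hydrogenolysis of the allylic C9–O bond on the metal surface. Fallback, setting out from 13 and returning at 14: Luche reduction (NaBH4, CeCl3·7H2O, MeOH, −78 °C) should give the quasi-equatorial allylic alcohol, 11-chloro-8α,9α-(isopropylidenedioxy)eremophil-1(10)-en-2β-ol F5. Hydroxyl-directed homogeneous hydrogenation ([Ir(cod)(PCy3)(py)]PF6, H2, CH2Cl2, rt) would then deliver hydrogen from the β face to give 11-chloro-8α,9α-(isopropylidenedioxy)-10βH-eremophilan-2β-ol F6. Oxidation (n-Pr4N[RuO4] cat., NMO, CH2Cl2) would return ketone 14.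

**Further compounds**

F1 | step 3 | (R)-4-benzyl-3-[(E)-but-2-enoyl]oxazolidin-2-one | C/C=C/C(=O)N1[C@H](Cc2ccccc2)COC1=O
F2 | step 3 | (R)-4-benzyl-3-{(3S)-3-[(1R,3R,5R)-3,6,6-trimethyl-2-oxobicyclo[3.1.1]heptan-3-yl]butanoyl}oxazolidin-2-one | CC1(C)[C@H]2C[C@](C)([C@@H](C)CC(=O)N3[C@H](Cc4ccccc4)COC3=O)C(=O)[C@@H]1C2
F3 | step 3 | (3S)-N-methoxy-N-methyl-3-[(1R,3R,5R)-3,6,6-trimethyl-2-oxobicyclo[3.1.1]heptan-3-yl]butanamide | CC1(C)[C@H]2C[C@](C)([C@@H](C)CC(=O)N(C)OC)C(=O)[C@@H]1C2
F4 | step 5 | 2-(tert-butyldimethylsilyloxy)-11-chloroeremophila-1,9-diene | CC(C)(Cl)[C@H]1C[C@@]2(C)C(C=C(O[Si](C)(C)C(C)(C)C)C[C@@H]2C)=CC1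
F5 | step 8 | 11-chloro-8α,9α-(isopropylidenedioxy)eremophil-1(10)-en-2β-ol | CC(C)(Cl)[C@H]1C[C@@]2(C)C(=C[C@H](O)C[C@@H]2C)[C@@H]3OC(C)(C)O[C@@H]31
F6 | step 8 | 11-chloro-8α,9α-(isopropylidenedioxy)-10βH-eremophilan-2β-ol | CC(C)(Cl)[C@H]1C[C@@]2(C)[C@H](C[C@H](O)C[C@@H]2C)[C@@H]3OC(C)(C)O[C@@H]31
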